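**Retrosynthetic overview**

1. Ring numbering: C1 carries the side chain, C2 the methyl group, C3–C5 are CH2, C6 is CMe2. The cyclohexene ring is made first; the butenolide ring is made last from a 3-furyl group carried through the route (singlet oxygen, then NaBH4).
2. Side chain: the (Z)-C(CH2OH)=CH alkene comes from a Still–Gennari olefination of an (R)-β-silyloxy aldehyde (stereocentre from Noyori hydrogenation of a β-keto ester) with an α-alkylated phosphonoacetate, then ester reduction. The (E)-C(CH3)=CH alkene comes from zirconium-catalysed methylalumination of a terminal alkyne and oxirane opening.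
3. Ring: C6 is disconnected to a ketone (C=O to CMe2 by geminal dimethylation). The resulting 2-alkyl-3-methylcyclohex-2-enone is cut at C4–C5 and C1=C2 into a methyl ketone (C5–C6–C1 plus chain) and a methyl vinyl ketone unit (C2–C3–C4): a (3+3) Michael–aldol annulation.
4. Enabling feature: the quaternary ring carbon C6 lies between C5 and C1 and is 1,5-related to the methyl-bearing alkene carbon C2. At the ketone oxidation level C6 makes C5 a Michael donor and C1 an aldol donor toward a C2 carbonyl, so the tetrasubstituted C1=C2 alkene is an aldol-condensation alkene; the C6 oxygen is afterwards replaced by the two methyl groups.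

Key step: step 2

Remark: 3-(trimethylsilyl)but-3-en-2-one and ethyl 3-(furan-3-yl)-3-oxopropanoate are taken as catalogue compounds.

**Route**

Step 1
Reactants: 1 hex-5-ynoic acid
Product: 4 7-(trimethylsilyl)hept-6-yn-2-one, via trilithium adduct 2 (not isolated), via tris-silyl ketal 3 (not isolated)
Conditions: MeLi (3.3 equiv), THF, 0 °C → rt; Me3SiCl (excess), rt; 1 M HCl
Reagents that add atoms: methyllithium, [Li]C; chlorotrimethylsilane, C[Si](C)(C)Cl
Why: Carboxylic acid to methyl ketone by addition of MeLi to the lithium carboxylate (Rubottom protocol): the Me3SiCl quench traps the geminal dialkoxide and C-silylates the acetylide before any ketone meets MeLi, and acid hydrolysis then releases only the ketone; no stereocentre.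

Step 2
Reactants: 4 7-(trimethylsilyl)hept-6-yn-2-one; 5 3-(trimethylsilyl)but-3-en-2-one
Product: 9 2-(but-3-yn-1-yl)-3-methylcyclohex-2-en-1-one, via Michael adduct 6 (not isolated), via diketone 7 (not isolated), via ketol 8 (not isolated)
Conditions: LiN(i-Pr)2, THF, −78 °C; 5, −78 → −20 °C; then KOH, MeOH–H2O, 65 °C
Reagents that add atoms: none
Why: The kinetic lithium enolate of 4 (deprotonation of the CH3 group at −78 °C) adds in a Michael reaction to the CH2 terminus of the α-silyl enone 5, whose silyl group stabilises the adduct enolate and suppresses polymerisation and proton exchange (ring bond C4–C5). Methanolic KOH then removes both C–Si groups, and diketone 7 undergoes a reversible intramolecular aldol addition of its internal α-carbon (future C1) to the methyl ketone carbonyl (future C2), followed by E1cB loss of water (ring bond C1=C2). The closest known reaction type is the Robinson annulation in its aprotic α-silyl vinyl ketone form, combined with the base cyclisation of 2,6-diketones to 2-alkyl-3-methylcyclohex-2-enones. The six-membered ring closes in a 6-(enolendo)-exo-trig aldol mode, and no stereocentre remains in 9 because both ketol centres of 8 are destroyed on dehydration. Two regioselectivities are needed: Michael attack through the methyl carbon, secured by kinetic enolate formation and the fast silylated acceptor, and ring closure by the internal CH2 instead of the terminal CH3, expected because the aldol additions are reversible and dehydration leads to the more substituted, more stable tetrasubstituted enone. The carbonyl group that drives both bond formations sits on C6 and is removed in step 3.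

Step 3
Reactants: 9 2-(but-3-yn-1-yl)-3-methylcyclohex-2-en-1-one
Product: 11 2-(but-3-yn-1-yl)-1,3,3-trimethylcyclohex-1-ene, via titanium alkoxide 10 (not isolated)
Conditions: Me2Zn + TiCl4 (gives Me2TiCl2, 2.5 equiv), CH2Cl2, −40 → 0 °C
Reagents that add atoms: dimethylzinc, C[Zn]C (its methyl groups are delivered through dimethyltitanium dichloride, C[Ti](C)(Cl)Cl, formed in the flask with TiCl4)
Why: Reetz geminal dimethylation of a ketone: Me2TiCl2 transfers one methyl to the carbonyl carbon, the tertiary allylic titanium alkoxide 10 ionises to a 1,3-dimethyl-2-alkylcyclohexenyl cation and a second Ti–CH3 collapses onto the carbon that carried the oxygen, and because the two termini of this cation are equivalent by symmetry only the 1,3,3-trimethylcyclohexene constitution of 11 can result; no stereocentre.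

Step 4
Reactants: 11 2-(but-3-yn-1-yl)-1,3,3-trimethylcyclohex-1-ene
Product: 14 (E)-4-methyl-6-(2,6,6-trimethylcyclohex-1-en-1-yl)hex-3-en-1-ol, via alkenylalane 12 (not isolated), via lithium alanate 13 (not isolated)
Conditions: Me3Al, Cp2ZrCl2 (cat.), CH2Cl2, 0 °C → rt; n-BuLi, THF, −78 °C; oxirane, −78 → 0 °C; 1 M HCl, 0 °C
Reagents that add atoms: trimethylaluminium, C[Al](C)C; oxirane, C1CO1
Why: Negishi zirconium-catalysed methylalumination adds CH3 and Al syn across the terminal alkyne with CH3 on the internal carbon, which fixes the (E) geometry of the trisubstituted alkene, and the derived lithium alanate opens oxirane with retention at the alkenyl carbon; no stereocentre.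

Step 5
Reactants: 14 (E)-4-methyl-6-(2,6,6-trimethylcyclohex-1-en-1-yl)hex-3-en-1-ol
Product: 15 2-[(E)-6-iodo-3-methylhex-3-en-1-yl]-1,3,3-trimethylcyclohex-1-ene
Conditions: I2, PPh3, imidazole, CH2Cl2, 0 °C → rt
Reagents that add atoms: iodine, II
Why: Iodination of a primary alcohol through its alkoxyphosphonium salt (Appel-type reaction under Garegg–Samuelsson conditions), an SN2 displacement that does not touch the alkenes.

Step 6
Reactants: 15 2-[(E)-6-iodo-3-methylhex-3-en-1-yl]-1,3,3-trimethylcyclohex-1-ene; 16 methyl 2-[bis(2,2,2-trifluoroethoxy)phosphoryl]acetate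
Product: 17 methyl (E)-2-[bis(2,2,2-trifluoroethoxy)phosphoryl]-6-methyl-8-(2,6,6-trimethylcyclohex-1-en-1-yl)oct-5-enoate (racemic)
Conditions: NaH, DMF, 0 °C; then 15, 40 °C (16 in excess)
Reagents that add atoms: none
Why: SN2 C-alkylation of the sodium salt of the phosphonoacetate by a primary iodide, with 16 in excess to suppress dialkylation; the new centre is racemic and is destroyed in step 10.

Step 7
Reactants: 18 ethyl 3-(furan-3-yl)-3-oxopropanoate
Product: 19 ethyl (3R)-3-(furan-3-yl)-3-hydroxypropanoate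
Conditions: H2 (50 atm), RuCl2[(S)-BINAP] (1 mol %), EtOH, 50 °C
Reagents that add atoms: none
Why: Noyori asymmetric hydrogenation of a β-keto ester: the substrate chelates ruthenium through both carbonyl groups and the (S)-BINAP ligand exposes the ketone face that gives the (R)-carbinol (the sense that gives (R)-3-hydroxybutanoates with the (R)-ligand, the descriptor being reversed here because the furyl group outranks CH2CO2Et); the furan is not reduced.

Step 8
Reactants: 19 ethyl (3R)-3-(furan-3-yl)-3-hydroxypropanoate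
Product: 20 ethyl (3R)-3-[(tert-butyldimethylsilyl)oxy]-3-(furan-3-yl)propanoate
Conditions: t-BuMe2SiCl, imidazole, DMF, rt
Reagents that add atoms: tert-butyldimethylsilyl chloride, CC(C)(C)[Si](C)(C)Cl
Why: Standard O-silylation of a secondary alcohol (Corey conditions); the C–O bond of the stereocentre is not broken.

Step 9
Reactants: 20 ethyl (3R)-3-[(tert-butyldimethylsilyl)oxy]-3-(furan-3-yl)propanoate
Product: 21 (3R)-3-[(tert-butyldimethylsilyl)oxy]-3-(furan-3-yl)propanal
Conditions: i-Bu2AlH (1.1 equiv), CH2Cl2, −78 °C; aqueous potassium sodium tartrate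
Reagents that add atoms: none
Why: Partial reduction of an ester by i-Bu2AlH: the tetrahedral aluminium hemiacetal is stable at −78 °C and gives the aldehyde on work-up; the stereocentre is β to the carbonyl and cannot epimerise by enolisation.

Step 10
Reactants: 17 methyl (E)-2-[bis(2,2,2-trifluoroethoxy)phosphoryl]-6-methyl-8-(2,6,6-trimethylcyclohex-1-en-1-yl)oct-5-enoate; 21 (3R)-3-[(tert-butyldimethylsilyl)oxy]-3-(furan-3-yl)propanal
Product: 22 methyl (2Z,5R)-5-[(tert-butyldimethylsilyl)oxy]-5-(furan-3-yl)-2-[(3E)-4-methyl-6-(2,6,6-trimethylcyclohex-1-en-1-yl)hex-3-en-1-yl]pent-2-enoate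
Conditions: 17, KN(SiMe3)2, 18-crown-6, THF, −78 °C; then 21
Reagents that add atoms: none
Why: Still–Gennari variant of the Horner–Wadsworth–Emmons reaction: the electron-poor bis(trifluoroethyl) phosphonate with a dissociated potassium counter-ion eliminates from the kinetic adduct, which places the ester cis to the aldehyde-derived CH2 and so sets the (Z) trisubstituted alkene; the silyloxy stereocentre is not involved.

Step 11
Reactants: 22 methyl (2Z,5R)-5-[(tert-butyldimethylsilyl)oxy]-5-(furan-3-yl)-2-[(3E)-4-methyl-6-(2,6,6-trimethylcyclohex-1-en-1-yl)hex-3-en-1-yl]pent-2-enoate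
Product: 23 (2Z,5R)-5-[(tert-butyldimethylsilyl)oxy]-5-(furan-3-yl)-2-[(3E)-4-methyl-6-(2,6,6-trimethylcyclohex-1-en-1-yl)hex-3-en-1-yl]pent-2-en-1-ol
Conditions: i-Bu2AlH (2.5 equiv), CH2Cl2, −78 → 0 °C; aqueous potassium sodium tartrate
Reagents that add atoms: none
Why: 1,2-Reduction of the conjugated ester to the allylic alcohol by i-Bu2AlH with retention of the alkene geometry; furan and silyl ether are inert.

Step 12
Reactants: 23 (2Z,5R)-5-[(tert-butyldimethylsilyl)oxy]-5-(furan-3-yl)-2-[(3E)-4-methyl-6-(2,6,6-trimethylcyclohex-1-en-1-yl)hex-3-en-1-yl]pent-2-en-1-ol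
Product: 24 (2Z,5R)-5-(furan-3-yl)-2-[(3E)-4-methyl-6-(2,6,6-trimethylcyclohex-1-en-1-yl)hex-3-en-1-yl]pent-2-ene-1,5-diol
Conditions: Bu4NF, THF, 0 °C → rt
Reagents that add atoms: none
Why: Fluoride-induced cleavage of the silyl ether, driven by Si–F bond formation; the C–O bond of the carbinol centre is not broken.

Step 13
Reactants: 24 (2Z,5R)-5-(furan-3-yl)-2-[(3E)-4-methyl-6-(2,6,6-trimethylcyclohex-1-en-1-yl)hex-3-en-1-yl]pent-2-ene-1,5-diol
Product: 26 5-hydroxy-4-[(1R,3Z,7E)-1-hydroxy-4-(hydroxymethyl)-8-methyl-10-(2,6,6-trimethylcyclohex-1-en-1-yl)deca-3,7-dien-1-yl]furan-2(5H)-one (both C5 epimers), via endoperoxide 25 (not isolated)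
Conditions: O2, hν, rose bengal, i-Pr2NEt, CH2Cl2–MeOH, −78 °C
Reagents that add atoms: dioxygen (as singlet oxygen), O=O
Why: Base-directed photooxygenation of a 3-substituted furan: singlet oxygen adds across C2 and C5 of the furan in a (4+2) cycloaddition, and the hindered amine removes the less hindered bridgehead hydrogen of endoperoxide 25 (the one remote from the substituent), so that this carbon becomes the lactone carbonyl and the 4-substituted 5-hydroxybutenolide results; the electron-rich furan should react faster at −78 °C than the hindered ring alkene and the trisubstituted alkenes, as in furanoterpenoids of this family.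

Step 14
Reactants: 26 5-hydroxy-4-[(1R,3Z,7E)-1-hydroxy-4-(hydroxymethyl)-8-methyl-10-(2,6,6-trimethylcyclohex-1-en-1-yl)deca-3,7-dien-1-yl]furan-2(5H)-one
Product: 28 4-[(1R,3Z,7E)-1-hydroxy-4-(hydroxymethyl)-8-methyl-10-(2,6,6-trimethylcyclohex-1-en-1-yl)deca-3,7-dien-1-yl]furan-2(5H)-one, via hydroxy carboxylate 27 (not isolated)
Conditions: NaBH4, EtOH, 0 °C; then 1 M HCl
Reagents that add atoms: none
Why: NaBH4 reduces the aldehyde of the ring-opened formyl acrylate tautomer of the hydroxybutenolide, and acidification closes the γ-hydroxy acid 27 (CH2OH cis to the carboxylate) to the butenolide; the conjugated lactone and the carbinol centre are not affected at 0 °C.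

**Compound list**

1 | hex-5-ynoic acid | C#CCCCC(=O)O | starting material
2 | 2,2-bis(lithiooxy)-7-lithiohept-6-yne (trilithium adduct) | [Li]C#CCCCC(C)(O[Li])O[Li] | intermediate
3 | 2,2-bis(trimethylsilyloxy)-7-(trimethylsilyl)hept-6-yne | C[Si](C)(C)C#CCCCC(C)(O[Si](C)(C)C)O[Si](C)(C)C | intermediate
4 | 7-(trimethylsilyl)hept-6-yn-2-one | CC(=O)CCCC#C[Si](C)(C)C | intermediate
5 | 3-(trimethylsilyl)but-3-en-2-one | CC(=O)C(=C)[Si](C)(C)C | starting material
6 | 3,11-bis(trimethylsilyl)undec-10-yne-2,6-dione (racemic, formed as its lithium enolate) | CC(=O)C(CCC(=O)CCCC#C[Si](C)(C)C)[Si](C)(C)C | intermediate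
7 | undec-10-yne-2,6-dione | CC(=O)CCCC(=O)CCCC#C | intermediate
8 | 2-(but-3-yn-1-yl)-3-hydroxy-3-methylcyclohexan-1-one (diastereomer mixture) | CC1(O)CCCC(=O)C1CCC#C | intermediate
9 | 2-(but-3-yn-1-yl)-3-methylcyclohex-2-en-1-one | CC1=C(CCC#C)C(=O)CCC1 | intermediate
10 | dichloro(methyl)titanium 2-(but-3-yn-1-yl)-1,3-dimethylcyclohex-2-en-1-olate (racemic) | CC1=C(CCC#C)C(C)(O[Ti](C)(Cl)Cl)CCC1 | intermediate
11 | 2-(but-3-yn-1-yl)-1,3,3-trimethylcyclohex-1-ene | CC1=C(CCC#C)C(C)(C)CCC1 | intermediate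
12 | dimethyl[(E)-2-methyl-4-(2,6,6-trimethylcyclohex-1-en-1-yl)but-1-en-1-yl]alane | C[Al](C)/C=C(C)/CCC1=C(C)CCCC1(C)C | intermediate
13 | lithium butyldimethyl[(E)-2-methyl-4-(2,6,6-trimethylcyclohex-1-en-1-yl)but-1-en-1-yl]aluminate | CCCC[Al-](C)(C)/C=C(C)/CCC1=C(C)CCCC1(C)C.[Li+] | intermediate
14 | (E)-4-methyl-6-(2,6,6-trimethylcyclohex-1-en-1-yl)hex-3-en-1-ol | OCC/C=C(C)/CCC1=C(C)CCCC1(C)C | intermediate
15 | 2-[(E)-6-iodo-3-methylhex-3-en-1-yl]-1,3,3-trimethylcyclohex-1-ene | ICC/C=C(C)/CCC1=C(C)CCCC1(C)C | intermediate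
16 | methyl 2-[bis(2,2,2-trifluoroethoxy)phosphoryl]acetate | COC(=O)CP(=O)(OCC(F)(F)F)OCC(F)(F)F | starting material
17 | methyl (E)-2-[bis(2,2,2-trifluoroethoxy)phosphoryl]-6-methyl-8-(2,6,6-trimethylcyclohex-1-en-1-yl)oct-5-enoate (racemic) | COC(=O)C(CC/C=C(C)/CCC1=C(C)CCCC1(C)C)P(=O)(OCC(F)(F)F)OCC(F)(F)F | intermediate
18 | ethyl 3-(furan-3-yl)-3-oxopropanoate | CCOC(=O)CC(=O)c1ccoc1 | starting material
19 | ethyl (3R)-3-(furan-3-yl)-3-hydroxypropanoate | CCOC(=O)C[C@@H](O)c1ccoc1 | intermediate
20 | ethyl (3R)-3-[(tert-butyldimethylsilyl)oxy]-3-(furan-3-yl)propanoate | CCOC(=O)C[C@@H](O[Si](C)(C)C(C)(C)C)c1ccoc1 | intermediate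
21 | (3R)-3-[(tert-butyldimethylsilyl)oxy]-3-(furan-3-yl)propanal | O=CC[C@@H](O[Si](C)(C)C(C)(C)C)c1ccoc1 | intermediate
22 | methyl (2Z,5R)-5-[(tert-butyldimethylsilyl)oxy]-5-(furan-3-yl)-2-[(3E)-4-methyl-6-(2,6,6-trimethylcyclohex-1-en-1-yl)hex-3-en-1-yl]pent-2-enoate | CC1=C(CC/C(C)=C/CC/C(=C/C[C@@H](O[Si](C)(C)C(C)(C)C)c2ccoc2)C(=O)OC)C(C)(C)CCC1 | intermediate
23 | (2Z,5R)-5-[(tert-butyldimethylsilyl)oxy]-5-(furan-3-yl)-2-[(3E)-4-methyl-6-(2,6,6-trimethylcyclohex-1-en-1-yl)hex-3-en-1-yl]pent-2-en-1-ol | CC1=C(CC/C(C)=C/CC/C(=C/C[C@@H](O[Si](C)(C)C(C)(C)C)c2ccoc2)CO)C(C)(C)CCC1 | intermediate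
24 | (2Z,5R)-5-(furan-3-yl)-2-[(3E)-4-methyl-6-(2,6,6-trimethylcyclohex-1-en-1-yl)hex-3-en-1-yl]pent-2-ene-1,5-diol | CC1=C(CC/C(C)=C/CC/C(=C/C[C@@H](O)c2ccoc2)CO)C(C)(C)CCC1 | intermediate
25 | (2Z,5R)-2-[(3E)-4-methyl-6-(2,6,6-trimethylcyclohex-1-en-1-yl)hex-3-en-1-yl]-5-(2,3,7-trioxabicyclo[2.2.1]hept-5-en-5-yl)pent-2-ene-1,5-diol (furan endoperoxide, diastereomers at the bicycle) | CC1=C(CC/C(C)=C/CC/C(=C/C[C@@H](O)C2=CC3OOC2O3)CO)C(C)(C)CCC1 | intermediate
26 | 5-hydroxy-4-[(1R,3Z,7E)-1-hydroxy-4-(hydroxymethyl)-8-methyl-10-(2,6,6-trimethylcyclohex-1-en-1-yl)deca-3,7-dien-1-yl]furan-2(5H)-one (both C5 epimers) | CC1=C(CC/C(C)=C/CC/C(=C/C[C@@H](O)C2=CC(=O)OC2O)CO)C(C)(C)CCC1 | intermediate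
27 | sodium (2E)-4-hydroxy-3-[(1R,3Z,7E)-1-hydroxy-4-(hydroxymethyl)-8-methyl-10-(2,6,6-trimethylcyclohex-1-en-1-yl)deca-3,7-dien-1-yl]but-2-enoate | CC1=C(CC/C(C)=C/CC/C(=C/C[C@@H](O)/C(CO)=C/C(=O)[O-])CO)C(C)(C)CCC1.[Na+] | intermediate
28 | 4-[(1R,3Z,7E)-1-hydroxy-4-(hydroxymethyl)-8-methyl-10-(2,6,6-trimethylcyclohex-1-en-1-yl)deca-3,7-dien-1-yl]furan-2(5H)-one | CC1=C(CC/C(C)=C/CC/C(=C/C[C@@H](O)C2=CC(=O)OC2)CO)C(C)(C)CCC1 | target

**Step count and risks**

Total step count: 14. Longest linear sequence: 11 steps (steps 1–6 and 10–14); the aldehyde branch (steps 7–9) has 3 steps.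

Steps most likely to fail:

1. Step 3 (geminal dimethylation). The allyl cation may lose a proton to give cyclohexadienes, or the second methyl transfer may be slow so that the cation oligomerises. Fallback: thioacetal cross-coupling in place of cation chemistry. Setting out from enone 9, ethane-1,2-dithiol and BF3·OEt2 give the dithiolane 6-(but-3-yn-1-yl)-7-methyl-1,4-dithiaspiro[4.5]dec-6-ene F1. MeMgI with catalytic NiCl2(PPh3)2 in refluxing benzene–THF (nickel-catalysed geminal dimethylation of an allylic dithioacetal; the alkyne is carried as its magnesium acetylide and recovered on work-up) then replaces both C–S bonds by methyl groups. The route is rejoined at 11.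

2. Step 2 (annulation). Proton transfer may scramble the enolate before the Michael addition, or diketone 7 may close through its terminal methyl group to a 3-alkylcyclohex-2-enone. Fallback: ring closure by acylation, which has only one six-membered option and makes the same two ring bonds. Setting out from ketone 4, LiN(i-Pr)2 and then methyl acrylate (Michael addition through the methyl carbon) give methyl 5-oxo-10-(trimethylsilyl)dec-9-ynoate F2 as its enolate. KOtBu closes it by Claisen (Dieckmann-type) condensation through the internal CH2 group, and methanolic K2CO3 work-up gives 2-(but-3-yn-1-yl)cyclohexane-1,3-dione F3. MeOH and TsOH give the vinylogous ester 2-(but-3-yn-1-yl)-3-methoxycyclohex-2-en-1-one F4, and MeLi followed by aqueous HCl (Stork–Danheiser carbonyl transposition) gives enone 9, where the route is rejoined.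

3. Step 13 (photooxygenation at the end). Singlet oxygen may also undergo ene reactions at the tetrasubstituted ring alkene or the trisubstituted alkenes, or the endoperoxide may be deprotonated at the wrong bridgehead. Fallback: the oxidation is moved to an alkene-free stage and the butenolide is carried through the hydride steps as a 2-silyloxyfuran.
   - Setting out from ester 20, the same photooxygenation gives ethyl (3R)-3-[(tert-butyldimethylsilyl)oxy]-3-(2-hydroxy-5-oxo-2,5-dihydrofuran-3-yl)propanoate F5, and NaBH4 then acid gives ethyl (3R)-3-[(tert-butyldimethylsilyl)oxy]-3-(5-oxo-2,5-dihydrofuran-3-yl)propanoate F6.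
   - i-Pr3SiOSO2CF3 and Et3N convert the butenolide into ethyl (3R)-3-[(tert-butyldimethylsilyl)oxy]-3-{5-[(triisopropylsilyl)oxy]furan-3-yl}propanoate F7, which should be inert to hydride and to the phosphonate anion.
   - i-Bu2AlH at −78 °C gives (3R)-3-[(tert-butyldimethylsilyl)oxy]-3-{5-[(triisopropylsilyl)oxy]furan-3-yl}propanal F8. Olefination with 17 as in step 10 gives methyl (2Z,5R)-5-[(tert-butyldimethylsilyl)oxy]-2-[(3E)-4-methyl-6-(2,6,6-trimethylcyclohex-1-en-1-yl)hex-3-en-1-yl]-5-{5-[(triisopropylsilyl)oxy]furan-3-yl}pent-2-enoate F9. i-Bu2AlH gives (2Z,5R)-5-[(tert-butyldimethylsilyl)oxy]-2-[(3E)-4-methyl-6-(2,6,6-trimethylcyclohex-1-en-1-yl)hex-3-en-1-yl]-5-{5-[(triisopropylsilyl)oxy]furan-3-yl}pent-2-en-1-ol F10.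
   - HF·pyridine removes both silyl groups, the liberated 2-hydroxyfuran tautomerising to the conjugated butenolide. The route is rejoined at the target 28.

Further compounds
F1 | step 3 | 6-(but-3-yn-1-yl)-7-methyl-1,4-dithiaspiro[4.5]dec-6-ene | CC1=C(CCC#C)C2(SCCS2)CCC1
F2 | step 2 | methyl 5-oxo-10-(trimethylsilyl)dec-9-ynoate | COC(=O)CCCC(=O)CCCC#C[Si](C)(C)C
F3 | step 2 | 2-(but-3-yn-1-yl)cyclohexane-1,3-dione | O=C1CCCC(=O)C1CCC#C
F4 | step 2 | 2-(but-3-yn-1-yl)-3-methoxycyclohex-2-en-1-one | COC1=C(CCC#C)C(=O)CCC1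
F5 | step 13 | ethyl (3R)-3-[(tert-butyldimethylsilyl)oxy]-3-(2-hydroxy-5-oxo-2,5-dihydrofuran-3-yl)propanoate | CCOC(=O)C[C@@H](O[Si](C)(C)C(C)(C)C)C1=CC(=O)OC1O
F6 | step 13 | ethyl (3R)-3-[(tert-butyldimethylsilyl)oxy]-3-(5-oxo-2,5-dihydrofuran-3-yl)propanoate | CCOC(=O)C[C@@H](O[Si](C)(C)C(C)(C)C)C1=CC(=O)OC1
F7 | step 13 | ethyl (3R)-3-[(tert-butyldimethylsilyl)oxy]-3-{5-[(triisopropylsilyl)oxy]furan-3-yl}propanoate | CCOC(=O)C[C@@H](O[Si](C)(C)C(C)(C)C)c1coc(O[Si](C(C)C)(C(C)C)C(C)C)c1
F8 | step 13 | (3R)-3-[(tert-butyldimethylsilyl)oxy]-3-{5-[(triisopropylsilyl)oxy]furan-3-yl}propanal | O=CC[C@@H](O[Si](C)(C)C(C)(C)C)c1coc(O[Si](C(C)C)(C(C)C)C(C)C)c1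
F9 | step 13 | methyl (2Z,5R)-5-[(tert-butyldimethylsilyl)oxy]-2-[(3E)-4-methyl-6-(2,6,6-trimethylcyclohex-1-en-1-yl)hex-3-en-1-yl]-5-{5-[(triisopropylsilyl)oxy]furan-3-yl}pent-2-enoate | CC1=C(CC/C(C)=C/CC/C(=C/C[C@@H](O[Si](C)(C)C(C)(C)C)c2coc(O[Si](C(C)C)(C(C)C)C(C)C)c2)C(=O)OC)C(C)(C)CCC1
F10 | step 13 | (2Z,5R)-5-[(tert-butyldimethylsilyl)oxy]-2-[(3E)-4-methyl-6-(2,6,6-trimethylcyclohex-1-en-1-yl)hex-3-en-1-yl]-5-{5-[(triisopropylsilyl)oxy]furan-3-yl}pent-2-en-1-ol | CC1=C(CC/C(C)=C/CC/C(=C/C[C@@H](O[Si](C)(C)C(C)(C)C)c2coc(O[Si](C(C)C)(C(C)C)C(C)C)c2)CO)C(C)(C)CCC1
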